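**Retrosynthetic overview**
1. The strategy rests on ring A: its carbons C4a and C8a are the enol-ether double bond of ring C, so C5–C8 (5-OH, 6-prenyl, 7-O, 8-prenyl) can be annulated onto a 2-aryl-2,3-dihydro-4H-pyran-4-one that already carries ring B and the (2S) centre.
2. Ring A ⇒ α-diazoketone 14 + siloxyalkyne 19 (photo-Wolff, [2+2], four-electron opening, six-electron closure; bonds C8–C8a, C5–C6, C7–C8, C4a–C5); only two silyl groups are removed afterwards.
3. 14 ⇒ ketone 12 (detrifluoroacetylative diazo transfer) ⇒ acid 8 + homoprenylzinc 10 (Negishi acylation) ⇒ ester 7.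
4. Ring C and C2 ⇒ enantioselective vinylogous Mukaiyama aldol of ring-B aldehyde 3 with bis-silyl dienol ether 5 of ethyl 2,4-dioxopentanoate, then cyclodehydration; 3 from 5-iodovanillin; 19 from 4-methylpent-3-enoic acid by ynolate O-silylation.
5. Order of ring formation: ring B (purchased), ring C (step 4), ring A (step 11).

Key step: step 11

Abbreviations: prenyl = 3-methylbut-2-en-1-yl; Ar = 3-methoxy-5-prenyl-4-(triisopropylsilyloxy)phenyl; flavanone numbering (O1, C2, C3, C4, C4a, C5–C8, C8a) is used for ring A and ring C; L* = 1,5-bis{methyl[(11bS)-3,5-dimethyl-4-oxido-3,5-dihydro-4H-dinaphtho[2,1-d:1',2'-f][1,3,2]diazaphosphepin-4-yl]amino}pentane.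

Assumption: L* with (S)-binaphthyl units is taken to direct the silyl dienol ether to the Si face of the aromatic aldehyde (which gives 2S); if the configuration of 7 is found to be opposite, the antipode of L* is used with no other change.

**Route**

Step 1
Reactants: 1 5-iodovanillin (4-hydroxy-3-iodo-5-methoxybenzaldehyde)
Product: 2 3-iodo-5-methoxy-4-(triisopropylsilyloxy)benzaldehyde
Conditions: TIPSCl, imidazole, DMF, 40 °C
Reagents that add atoms: chlorotriisopropylsilane, CC(C)[Si](Cl)(C(C)C)C(C)C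
Why: O-silylation of the acidic phenol gives a hindered aryl silyl ether that should survive the later Lewis acid, amide base and organozinc steps.

Step 2
Reactants: 2 3-iodo-5-methoxy-4-(triisopropylsilyloxy)benzaldehyde
Product: 3 3-methoxy-5-prenyl-4-(triisopropylsilyloxy)benzaldehyde
Conditions: Bu3SnCH2CH=CMe2, Pd(PPh3)4 (5 mol %), DMF, 90 °C
Reagents that add atoms: tributyl(3-methylbut-2-en-1-yl)stannane, CC(C)=CC[Sn](CCCC)(CCCC)CCCC
Why: Stille coupling of the aryl iodide with the prenylstannane should transfer the allyl group at its primary carbon to give the linear prenyl arene, with the aldehyde and silyl ether untouched under fluoride-free conditions.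

Step 3
Reactants: 4 ethyl 2,4-dioxopentanoate
Product: 5 ethyl (2Z)-2,4-bis(trimethylsilyloxy)penta-2,4-dienoate
Conditions: TMSOTf (2.2 equiv), Et3N (2.5 equiv), Et2O, 0 °C to rt
Reagents that add atoms: trimethylsilyl trifluoromethanesulfonate, C[Si](C)(C)OS(=O)(=O)C(F)(F)F
Why: twofold soft enolisation and O-silylation of the 1,3-dicarbonyl unit, the standard preparation of 1,3-bis(silyloxy)dienes, gives a diene whose terminal CH2 is the nucleophilic carbon.

Step 4
Reactants: 3 3-methoxy-5-prenyl-4-(triisopropylsilyloxy)benzaldehyde; 5 ethyl (2Z)-2,4-bis(trimethylsilyloxy)penta-2,4-dienoate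
Product: 7 ethyl (2S)-2-Ar-4-oxo-3,4-dihydro-2H-pyran-6-carboxylate, via hydroxy diketo ester 6 (not isolated)
Conditions: SiCl4 (1.2 equiv), L* (5 mol %), i-Pr2NEt (0.1 equiv), CH2Cl2, −78 °C; aq. NaHCO3; then TFA (5 equiv), CH2Cl2, 0 °C
Reagents that add atoms: none
Why: catalytic enantioselective vinylogous Mukaiyama aldol in which the phosphoramide-bound chlorosilyl cation activates the aldehyde and leaves its Si face open to the terminal carbon of 5, setting the carbinol (later C2) as S, after which acid closes ring C by hemiketalisation onto the α-keto ester carbonyl and dehydration without breaking the carbinol C–O bond.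

Step 5
Reactants: 7 ethyl (2S)-2-Ar-4-oxo-3,4-dihydro-2H-pyran-6-carboxylate
Product: 8 (2S)-2-Ar-4-oxo-3,4-dihydro-2H-pyran-6-carboxylic acid
Conditions: Me3SnOH, ClCH2CH2Cl, 80 °C; 1 M HCl wash
Reagents that add atoms: trimethyltin hydroxide, C[Sn](C)(C)O
Why: tin hydroxide ester cleavage is close to neutral, so enolisation at C3 and the β-elimination of the ring oxygen that aqueous hydroxide could cause are avoided.

Step 6
Reactants: 9 5-bromo-2-methylpent-2-ene
Product: 10 (4-methylpent-3-en-1-yl)zinc bromide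
Conditions: Zn dust (activated with BrCH2CH2Br and TMSCl), LiCl, THF, 50 °C
Reagents that add atoms: zinc, [Zn]
Why: oxidative insertion of LiCl-activated zinc into the primary alkyl bromide gives an alkylzinc halide that is inert to ketones and enones.

Step 7
Reactants: 8 (2S)-2-Ar-4-oxo-3,4-dihydro-2H-pyran-6-carboxylic acid; 10 (4-methylpent-3-en-1-yl)zinc bromide
Product: 12 (2S)-2-Ar-6-(5-methylhex-4-enoyl)-2,3-dihydro-4H-pyran-4-one, via acid chloride 11 (not isolated)
Conditions: Me2C=C(Cl)NMe2, CH2Cl2, 0 °C to rt; then 10, Pd(PPh3)4 (5 mol %), THF, 0 °C to rt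
Reagents that add atoms: none
Why: Negishi acylation, in which the acid chloride made under neutral conditions adds oxidatively to zerovalent palladium and is alkylated by the organozinc, gives the ketone without any reagent that attacks the C4 ketone or the enone.

Step 8
Reactants: 12 (2S)-2-Ar-6-(5-methylhex-4-enoyl)-2,3-dihydro-4H-pyran-4-one
Product: 14 (2S)-2-Ar-6-(2-diazo-5-methylhex-4-enoyl)-2,3-dihydro-4H-pyran-4-one, via trifluoroacetyl diketone 13 (not isolated)
Conditions: LiN(SiMe3)2, THF, −78 °C; CF3CO2CH2CF3; aq. HCl; then MsN3, Et3N, H2O, MeCN, rt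
Reagents that add atoms: methanesulfonyl azide, CS(=O)(=O)N=[N+]=[N-]
Why: detrifluoroacetylative (Regitz-type) diazo transfer, in which the side-chain CH2 should be enolised in preference to C3–H because its carbonyl sits on the electron-poor C6 of an enedione whereas C3–H flanks a vinylogous ester carbonyl, and the trifluoroacetylated 1,3-diketone then accepts the diazo group with loss of the trifluoroacetyl group.

Step 9
Reactants: 15 4-methylpent-3-enoic acid
Product: 16 ethyl 4-methylpent-3-enoate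
Conditions: EtI, K2CO3, DMF, rt
Reagents that add atoms: iodoethane, CCI
Why: SN2 O-alkylation of the carboxylate avoids the acid-catalysed lactonisation and alkene migration to which this β,γ-unsaturated acid is prone under Fischer conditions.

Step 10
Reactants: 16 ethyl 4-methylpent-3-enoate
Product: 19 triisopropyl[(5-methylhex-4-en-1-yn-1-yl)oxy]silane, via dibromoketone enolate 17 (not isolated), via lithium ynolate 18 (not isolated)
Conditions: CH2Br2, lithium 2,2,6,6-tetramethylpiperidide (2.2 equiv), THF, −78 °C; n-BuLi, −78 °C to rt; then TIPSCl, 0 °C to rt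
Reagents that add atoms: dibromomethane, BrCBr; chlorotriisopropylsilane, CC(C)[Si](Cl)(C(C)C)C(C)C
Why: Kowalski ester homologation, in which LiCHBr2 adds to the ester, the dibromo enolate undergoes Br/Li exchange and 1,2-shift of the prenyl group with loss of LiBr to the ynolate, and the bulky silyl chloride traps the ynolate on oxygen.

Step 11
Reactants: 14 (2S)-2-Ar-6-(2-diazo-5-methylhex-4-enoyl)-2,3-dihydro-4H-pyran-4-one; 19 triisopropyl[(5-methylhex-4-en-1-yn-1-yl)oxy]silane
Product: 22 (2S)-2-Ar-5-hydroxy-6,8-diprenyl-7-(triisopropylsilyloxy)-2,3-dihydro-4H-chromen-4-one, via vinylketene 20 (not isolated), via cyclobutenone 21 (not isolated)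
Conditions: 19 (1.5 equiv), hν (300 nm), degassed ClCH2CH2Cl, rt; then 80 °C
Reagents that add atoms: none
Why: Proposed new method: light expels N2 from 14 and the 4-oxo-2,3-dihydropyran-6-yl group shifts from the acyl carbon to the diazo carbon (photo-Wolff rearrangement, bond C8–C8a), giving vinylketene 20; its ketene carbon is attacked by the prenyl-bearing β-carbon of ynol ether 19 and the zwitterion collapses ([2+2], bonds C5–C6 and C7–C8) to 4-vinylcyclobutenone 21. At 80 °C the strained ring of 21 opens by conrotatory four-electron electrocyclic cleavage to a dienylketene, which closes ring A by disrotatory six-electron electrocyclisation (bond C4a–C5, six-membered carbocycle) and enolises to the C5 phenol held by a hydrogen bond to the C4 ketone. The closest known reaction type is the Danheiser photochemical benzannulation of aryl and alkenyl α-diazo ketones with trialkylsiloxyalkynes; untested here is a push-pull β-alkoxy enone (dihydropyranone) as the vinyl partner. No stereocentre is created, and the C2 centre and the three prenyl groups meet neither acid nor base. The regiochemistry required (silyloxy carbon at C7 between the two prenyl-bearing carbons, ketene carbon at C5) is secured by the polarisation of the ynol ether, whose β-carbon is the nucleophile, and by C4a being the only terminus available for ring closure. Group migration has to outrun carbene chemistry (1,2-hydrogen shift from the prenyl CH2), which the concerted path from the s-Z conformer of the excited diazoketone is expected to favour.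

Step 12
Reactants: 22 (2S)-2-Ar-5-hydroxy-6,8-diprenyl-7-(triisopropylsilyloxy)-2,3-dihydro-4H-chromen-4-one
Product: 23 (2S)-5,7-dihydroxy-2-(4-hydroxy-3-methoxy-5-prenylphenyl)-6,8-diprenyl-2,3-dihydro-4H-chromen-4-one (CNP0235424.1)
Conditions: TBAF (2.5 equiv), AcOH (3 equiv), THF, 0 °C
Reagents that add atoms: none
Why: fluoride cleaves both aryl silyl ethers while acetic acid protonates the phenoxides as they form, so that base-induced opening of ring C (retro-oxa-Michael) and racemisation at C2 should not occur.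

**Compound list**
1 | 5-iodovanillin | COc1cc(C=O)cc(I)c1O | starting material
2 | 3-iodo-5-methoxy-4-(triisopropylsilyloxy)benzaldehyde | COc1cc(C=O)cc(I)c1O[Si](C(C)C)(C(C)C)C(C)C | intermediate
3 | 3-methoxy-5-prenyl-4-(triisopropylsilyloxy)benzaldehyde | COc1cc(C=O)cc(CC=C(C)C)c1O[Si](C(C)C)(C(C)C)C(C)C | intermediate
4 | ethyl 2,4-dioxopentanoate | CCOC(=O)C(=O)CC(C)=O | starting material
5 | ethyl (2Z)-2,4-bis(trimethylsilyloxy)penta-2,4-dienoate | CCOC(=O)/C(O[Si](C)(C)C)=C/C(=C)O[Si](C)(C)C | intermediate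
6 | ethyl (6S)-6-Ar-6-hydroxy-2,4-dioxohexanoate (enol forms) | COc1cc([C@H](CC(=O)CC(=O)C(=O)OCC)O)cc(CC=C(C)C)c1O[Si](C(C)C)(C(C)C)C(C)C | intermediate
7 | ethyl (2S)-2-Ar-4-oxo-3,4-dihydro-2H-pyran-6-carboxylate | COc1cc([C@@H]2CC(=O)C=C(C(=O)OCC)O2)cc(CC=C(C)C)c1O[Si](C(C)C)(C(C)C)C(C)C | intermediate
8 | (2S)-2-Ar-4-oxo-3,4-dihydro-2H-pyran-6-carboxylic acid | COc1cc([C@@H]2CC(=O)C=C(C(=O)O)O2)cc(CC=C(C)C)c1O[Si](C(C)C)(C(C)C)C(C)C | intermediate
9 | 5-bromo-2-methylpent-2-ene | CC(C)=CCCBr | starting material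
10 | (4-methylpent-3-en-1-yl)zinc bromide | CC(C)=CCC[Zn]Br | intermediate
11 | (2S)-2-Ar-4-oxo-3,4-dihydro-2H-pyran-6-carbonyl chloride | COc1cc([C@@H]2CC(=O)C=C(C(=O)Cl)O2)cc(CC=C(C)C)c1O[Si](C(C)C)(C(C)C)C(C)C | intermediate
12 | (2S)-2-Ar-6-(5-methylhex-4-enoyl)-2,3-dihydro-4H-pyran-4-one | COc1cc([C@@H]2CC(=O)C=C(C(=O)CCC=C(C)C)O2)cc(CC=C(C)C)c1O[Si](C(C)C)(C(C)C)C(C)C | intermediate
13 | (2S)-2-Ar-6-[5-methyl-2-(trifluoroacetyl)hex-4-enoyl]-2,3-dihydro-4H-pyran-4-one (side-chain centre unassigned, enolised) | COc1cc([C@@H]2CC(=O)C=C(C(=O)C(CC=C(C)C)C(=O)C(F)(F)F)O2)cc(CC=C(C)C)c1O[Si](C(C)C)(C(C)C)C(C)C | intermediate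
14 | (2S)-2-Ar-6-(2-diazo-5-methylhex-4-enoyl)-2,3-dihydro-4H-pyran-4-one | COc1cc([C@@H]2CC(=O)C=C(C(=O)C(=[N+]=[N-])CC=C(C)C)O2)cc(CC=C(C)C)c1O[Si](C(C)C)(C(C)C)C(C)C | intermediate
15 | 4-methylpent-3-enoic acid | CC(C)=CCC(=O)O | starting material
16 | ethyl 4-methylpent-3-enoate | CCOC(=O)CC=C(C)C | intermediate
17 | lithium 1,1-dibromo-5-methylhexa-1,4-dien-2-olate | [Li+].[O-]C(CC=C(C)C)=C(Br)Br | intermediate
18 | lithium 5-methylhex-4-en-1-yn-1-olate | [Li+].[O-]C#CCC=C(C)C | intermediate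
19 | triisopropyl[(5-methylhex-4-en-1-yn-1-yl)oxy]silane | CC(C)=CCC#CO[Si](C(C)C)(C(C)C)C(C)C | intermediate
20 | (2S)-2-Ar-6-(5-methyl-1-oxohexa-1,4-dien-2-yl)-2,3-dihydro-4H-pyran-4-one (vinylketene) | COc1cc([C@@H]2CC(=O)C=C(C(CC=C(C)C)=C=O)O2)cc(CC=C(C)C)c1O[Si](C(C)C)(C(C)C)C(C)C | intermediate
21 | 4-[(2S)-2-Ar-4-oxo-3,4-dihydro-2H-pyran-6-yl]-2,4-diprenyl-3-(triisopropylsilyloxy)cyclobut-2-en-1-one (both epimers at the ring quaternary carbon) | COc1cc([C@@H]2CC(=O)C=C(C3(CC=C(C)C)C(=O)C(CC=C(C)C)=C3O[Si](C(C)C)(C(C)C)C(C)C)O2)cc(CC=C(C)C)c1O[Si](C(C)C)(C(C)C)C(C)C | intermediate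
22 | (2S)-2-Ar-5-hydroxy-6,8-diprenyl-7-(triisopropylsilyloxy)-2,3-dihydro-4H-chromen-4-one | COc1cc([C@@H]2CC(=O)c3c(O)c(CC=C(C)C)c(O[Si](C(C)C)(C(C)C)C(C)C)c(CC=C(C)C)c3O2)cc(CC=C(C)C)c1O[Si](C(C)C)(C(C)C)C(C)C | intermediate
23 | (2S)-5,7-dihydroxy-2-(4-hydroxy-3-methoxy-5-prenylphenyl)-6,8-diprenyl-2,3-dihydro-4H-chromen-4-one | COc1cc([C@@H]2CC(=O)c3c(O)c(CC=C(C)C)c(O)c(CC=C(C)C)c3O2)cc(CC=C(C)C)c1O | target

**Step count**
Total: 12 steps. Longest linear sequence: 8 steps (steps 1, 2, 4, 5, 7, 8, 11, 12).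

**Steps most likely to fail**

1. Step 11 (key step, proposed new method). The enone and arene chromophores may compete for light, and the excited diazoketone may react as a carbene (1,2-hydrogen shift to a dienone) instead of rearranging. The push-pull vinylketene may also be too electron-poor at C4a for the six-electron closure, or may acylate the product phenol. Fallback by known chemistry, setting out from 3 and returning at 23:
   - Commercial 2,4,6-trihydroxyacetophenone is C-prenylated twice (prenyl bromide, DBU, THF) to 1-[2,4,6-trihydroxy-3,5-diprenylphenyl]ethanone F1 and protected (MOMCl, i-Pr2NEt) as the 4,6-bis(methoxymethyl) ether F2.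
   - Aldehyde 3 is desilylated (TBAF) to 5-prenylvanillin F3 and converted (MOMCl, i-Pr2NEt) into MOM ether F4.
   - Claisen–Schmidt condensation of F2 with F4 (KOH, EtOH) should give the protected chalcone F5, and 3 M HCl in MeOH removes the three MOM groups to give the tetrahydroxychalcone F6.
   - NaOAc in refluxing EtOH closes ring C by oxa-Michael addition to the racemic flavanone F7, and preparative HPLC on a chiral stationary phase delivers 23.

2. Step 8. Enolisation may occur at C3 of ring C instead of the side-chain CH2, leading to diazo transfer at C3 or to β-elimination of the ring oxygen with loss of the C2 centre. The fallback removes the competing ketone for the duration of the diazo transfer; it sets out from 7 and returns at 14: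
   - Luche reduction of 7 (NaBH4, CeCl3·7H2O, MeOH, −78 °C) should give the cis allylic alcohol ethyl (2S,4S)-2-Ar-4-hydroxy-3,4-dihydro-2H-pyran-6-carboxylate F8, which is silylated (TESCl, imidazole) to the triethylsilyl ether F9.
   - Me3SnOH cleaves the ester to acid F10, and the chloroenamine/Negishi sequence of step 7 with 10 gives ketone F11, whose side-chain CH2 is the only enolisable position.
   - The conditions of step 8 then give diazoketone F12.
   - HF·pyridine buffered with pyridine frees the allylic alcohol F13 while the hindered aryl silyl ether stays, and Dess–Martin periodinane with NaHCO3 restores the C4 ketone to give 14.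
   - The C4 configuration is of no consequence because it is erased in the last operation.

3. Step 4. The ester-substituted dienol ether may be too weak a nucleophile for the electron-rich aldehyde, may react through C3 instead of the terminal carbon, or may add with poor facial selectivity. The fallback sets the carbinol by reagent control; it sets out from 3 and returns at 7:
   - Brown allylation with (−)-B-allyldiisopinocampheylborane (Et2O, −78 °C, ethanolamine work-up) should give (1S)-1-Ar-but-3-en-1-ol F14, which is silylated (TESCl, imidazole) to F15.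
   - Wacker oxidation of the terminal alkene (PdCl2, CuCl, O2, DMF/H2O) gives methyl ketone F16; the trisubstituted prenyl alkenes are not expected to react.
   - Kinetic enolisation at the methyl group (LiN(SiMe3)2, THF, −78 °C) and Claisen condensation with diethyl oxalate give diketo ester F17.
   - TFA in wet CH2Cl2 removes the triethylsilyl group and effects cyclodehydration to 7.

**Further compounds**
F1 | step 11 | 1-[2,4,6-trihydroxy-3,5-bis(3-methylbut-2-en-1-yl)phenyl]ethanone | CC(=O)c1c(O)c(CC=C(C)C)c(O)c(CC=C(C)C)c1O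
F2 | step 11 | 1-[2-hydroxy-4,6-bis(methoxymethoxy)-3,5-bis(3-methylbut-2-en-1-yl)phenyl]ethanone | CC(=O)c1c(O)c(CC=C(C)C)c(OCOC)c(CC=C(C)C)c1OCOC
F3 | step 11 | 4-hydroxy-3-methoxy-5-(3-methylbut-2-en-1-yl)benzaldehyde | COc1cc(C=O)cc(CC=C(C)C)c1O
F4 | step 11 | 3-methoxy-4-(methoxymethoxy)-5-(3-methylbut-2-en-1-yl)benzaldehyde | COCOc1c(OC)cc(C=O)cc1CC=C(C)C
F5 | step 11 | (E)-1-[2-hydroxy-4,6-bis(methoxymethoxy)-3,5-diprenylphenyl]-3-[3-methoxy-4-(methoxymethoxy)-5-prenylphenyl]prop-2-en-1-one | COCOc1c(OC)cc(/C=C/C(=O)c2c(O)c(CC=C(C)C)c(OCOC)c(CC=C(C)C)c2OCOC)cc1CC=C(C)C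
F6 | step 11 | (E)-3-(4-hydroxy-3-methoxy-5-prenylphenyl)-1-(2,4,6-trihydroxy-3,5-diprenylphenyl)prop-2-en-1-one | COc1cc(/C=C/C(=O)c2c(O)c(CC=C(C)C)c(O)c(CC=C(C)C)c2O)cc(CC=C(C)C)c1O
F7 | step 11 | racemic 5,7-dihydroxy-2-(4-hydroxy-3-methoxy-5-prenylphenyl)-6,8-diprenyl-2,3-dihydro-4H-chromen-4-one | COc1cc(C2CC(=O)c3c(O)c(CC=C(C)C)c(O)c(CC=C(C)C)c3O2)cc(CC=C(C)C)c1O
F8 | step 8 | ethyl (2S,4S)-2-Ar-4-hydroxy-3,4-dihydro-2H-pyran-6-carboxylate | COc1cc([C@@H]2C[C@H](O)C=C(C(=O)OCC)O2)cc(CC=C(C)C)c1O[Si](C(C)C)(C(C)C)C(C)C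
F9 | step 8 | ethyl (2S,4S)-2-Ar-4-(triethylsilyloxy)-3,4-dihydro-2H-pyran-6-carboxylate | COc1cc([C@@H]2C[C@H](O[Si](CC)(CC)CC)C=C(C(=O)OCC)O2)cc(CC=C(C)C)c1O[Si](C(C)C)(C(C)C)C(C)C
F10 | step 8 | (2S,4S)-2-Ar-4-(triethylsilyloxy)-3,4-dihydro-2H-pyran-6-carboxylic acid | COc1cc([C@@H]2C[C@H](O[Si](CC)(CC)CC)C=C(C(=O)O)O2)cc(CC=C(C)C)c1O[Si](C(C)C)(C(C)C)C(C)C
F11 | step 8 | 1-[(2S,4S)-2-Ar-4-(triethylsilyloxy)-3,4-dihydro-2H-pyran-6-yl]-5-methylhex-4-en-1-one | COc1cc([C@@H]2C[C@H](O[Si](CC)(CC)CC)C=C(C(=O)CCC=C(C)C)O2)cc(CC=C(C)C)c1O[Si](C(C)C)(C(C)C)C(C)C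
F12 | step 8 | 2-diazo-1-[(2S,4S)-2-Ar-4-(triethylsilyloxy)-3,4-dihydro-2H-pyran-6-yl]-5-methylhex-4-en-1-one | COc1cc([C@@H]2C[C@H](O[Si](CC)(CC)CC)C=C(C(=O)C(=[N+]=[N-])CC=C(C)C)O2)cc(CC=C(C)C)c1O[Si](C(C)C)(C(C)C)C(C)C
F13 | step 8 | 2-diazo-1-[(2S,4S)-2-Ar-4-hydroxy-3,4-dihydro-2H-pyran-6-yl]-5-methylhex-4-en-1-one | COc1cc([C@@H]2C[C@H](O)C=C(C(=O)C(=[N+]=[N-])CC=C(C)C)O2)cc(CC=C(C)C)c1O[Si](C(C)C)(C(C)C)C(C)C
F14 | step 4 | (1S)-1-Ar-but-3-en-1-ol | COc1cc([C@H](CC=C)O)cc(CC=C(C)C)c1O[Si](C(C)C)(C(C)C)C(C)C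
F15 | step 4 | [(1S)-1-Ar-but-3-en-1-yl]oxy(triethyl)silane | COc1cc([C@H](CC=C)O[Si](CC)(CC)CC)cc(CC=C(C)C)c1O[Si](C(C)C)(C(C)C)C(C)C
F16 | step 4 | (4S)-4-Ar-4-(triethylsilyloxy)butan-2-one | COc1cc([C@H](CC(C)=O)O[Si](CC)(CC)CC)cc(CC=C(C)C)c1O[Si](C(C)C)(C(C)C)C(C)C
F17 | step 4 | ethyl (6S)-6-Ar-2,4-dioxo-6-(triethylsilyloxy)hexanoate | COc1cc([C@H](CC(=O)CC(=O)C(=O)OCC)O[Si](CC)(CC)CC)cc(CC=C(C)C)c1O[Si](C(C)C)(C(C)C)C(C)C
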